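The 2H-pyran ring is cut at its cis C3=C4 double bond and at the enol-ether bond O1–C8a. This exposes O1–C2–C3, with the quaternary C2 stereocentre, as intact (R)-linalool, and C4–C4a=C8a as the vinyl-bearing vinylogous acyl chloride of an acylfilicinic acid. In one pot the potassium alkoxide of linalool displaces chloride at C8a by addition–elimination and a ruthenium alkylidene then joins the two vinyl groups by ring-closing metathesis, closing the pyran with loss of ethene. The precursor, a 5-chloro-4-vinyl cyclohexadienone, comes from phloroglucinol and (R)-2-methylbutanoic acid by acylation, dearomatising gem-dimethylation, iodination, chlorination and Stille vinylation; both stereocentres are bought.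

Key step: step 6

Remark on numbering: the discussion uses the chromene numbering of the target (O1, C2, C3, C4, C4a, C5 to C8, C8a); the monocyclic triones are named as cyclohexa-2,4-dien-1-ones (their C5, C4 and C3 become C8a, C4a and C5) and are drawn as the enol tautomer that matches the target.

Assumption: (R)-(−)-linalool and (R)-2-methylbutanoic acid are bought in high enantiomeric purity; no step creates or corrects a stereocentre, so their purity limits that of the target.

Step 1
Reactants: 1 (R)-2-methylbutanoic acid; 2 phloroglucinol (benzene-1,3,5-triol)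
Product: 4 (2R)-2-methyl-1-(2,4,6-trihydroxyphenyl)butan-1-one, via (R)-2-methylbutanoyl chloride 3 (not isolated)
Conditions: 1, (COCl)2, cat. DMF, CH2Cl2, 0 °C to rt, volatiles removed; then 2, AlCl3 (3.5 equiv), PhNO2, 0 °C to rt; aq. HCl
Reagents that add atoms: none
Why: Friedel–Crafts C-acylation of the electron-rich triol by the acyl chloride–AlCl3 complex should give the mono-ketone, and because the chloride is made and used without amine base the α-stereocentre is not exposed to ketene formation or enolisation.

Step 2
Reactants: 4 (2R)-2-methyl-1-(2,4,6-trihydroxyphenyl)butan-1-one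
Product: 5 3,5-dihydroxy-6,6-dimethyl-2-[(2R)-2-methylbutanoyl]cyclohexa-2,4-dien-1-one
Conditions: NaOMe (4 equiv), MeI (2.5 equiv), MeOH, 0 °C to rt; aq. HCl
Reagents that add atoms: iodomethane, CI
Why: Dearomatising double C-methylation of the phloroglucinol polyanion at one free ring carbon (the classical acylfilicinic acid synthesis) should install the gem-dimethyl group, while the anionic ring keeps the acyl α-CH from being deprotonated by methoxide.

Step 3
Reactants: 5 3,5-dihydroxy-6,6-dimethyl-2-[(2R)-2-methylbutanoyl]cyclohexa-2,4-dien-1-one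
Product: 6 3,5-dihydroxy-4-iodo-6,6-dimethyl-2-[(2R)-2-methylbutanoyl]cyclohexa-2,4-dien-1-one
Conditions: NIS (1.05 equiv), CH2Cl2, 0 °C, dark
Reagents that add atoms: N-iodosuccinimide, O=C1CCC(=O)N1I
Why: Electrophilic α-iodination of a cyclic 1,3-dicarbonyl enol, in which the only ring CH, flanked by two enol oxygens, is the most nucleophilic carbon and should take up iodine selectively.

Step 4
Reactants: 6 3,5-dihydroxy-4-iodo-6,6-dimethyl-2-[(2R)-2-methylbutanoyl]cyclohexa-2,4-dien-1-one
Product: 7 5-chloro-3-hydroxy-4-iodo-6,6-dimethyl-2-[(2R)-2-methylbutanoyl]cyclohexa-2,4-dien-1-one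
Conditions: (COCl)2 (1.05 equiv), cat. DMF, CH2Cl2, 0 °C
Reagents that add atoms: oxalyl chloride, O=C(Cl)C(=O)Cl
Why: Vilsmeier-type conversion of a vinylogous acid into a β-chloro enone, in which the free enol oxygen next to the gem-dimethyl carbon is activated and replaced by chloride through addition–elimination while the other enol oxygen stays tied up in the hydrogen-bonded β-triketone chelate, the site preference also seen in O-alkylation of acylfilicinic acids.

Step 5
Reactants: 7 5-chloro-3-hydroxy-4-iodo-6,6-dimethyl-2-[(2R)-2-methylbutanoyl]cyclohexa-2,4-dien-1-one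
Product: 8 5-chloro-4-ethenyl-3-hydroxy-6,6-dimethyl-2-[(2R)-2-methylbutanoyl]cyclohexa-2,4-dien-1-one
Conditions: CH2=CHSnBu3, Pd2(dba)3 (cat.), AsPh3, CuI (cat.), NMP, rt
Reagents that add atoms: tributyl(vinyl)stannane, C=C[Sn](CCCC)(CCCC)CCCC
Why: Stille coupling in which zerovalent palladium should insert into the C–I bond of the α-iodo enone much faster than into the vinylogous acyl chloride, the neutral medium leaving the acidic enol and the C–Cl bond untouched.

Step 6
Reactants: 8 5-chloro-4-ethenyl-3-hydroxy-6,6-dimethyl-2-[(2R)-2-methylbutanoyl]cyclohexa-2,4-dien-1-one; 9 (R)-(−)-linalool ((3R)-3,7-dimethylocta-1,6-dien-3-ol)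
Product: 11 (2R)-5-hydroxy-2,8,8-trimethyl-6-[(2R)-2-methylbutanoyl]-2-(4-methylpent-3-en-1-yl)-2H-chromen-7(8H)-one, via linalyl enol ether 10 (not isolated)
Conditions: 9 (1.1 equiv), KH (2.1 equiv), THF, 0 °C; then 8, 0 °C to rt; AcOH (2 equiv); then second-generation Hoveyda–Grubbs catalyst RuCl2(H2IMes)(=CH-C6H4-2-OiPr) (5 mol%), CH2Cl2, 35 °C, dark
Reagents that add atoms: none
Why: Potassium linalyl oxide adds to C8a of the vinylogous acyl chloride in 8 and chloride leaves (addition–elimination, the known route from β-chloro enones and alkoxides to vinylogous esters), giving enol ether 10 in which the C4a vinyl group and the linalyl vinyl group are set for a six-membered closure. After acidification the ruthenium alkylidene joins these two terminal olefins by [2+2]/retro-[2+2] steps and releases ethene, the pyran thus closing at C3=C4 by ring-closing olefin metathesis with the cis geometry that the ring imposes, as in the known metathesis of 2-vinylaryl allyl ethers to 2H-chromenes. No stereocentre is formed: C2 is the carbinol carbon of (R)-linalool and none of its bonds is made or broken, while the acyl α-carbon is shielded in the basic stage because the trione is present as its chelated potassium enolate. Site selectivity at C8a is secured by chloride being the only leaving group, and chemoselectivity of the metathesis by the much higher reactivity of the two monosubstituted olefins over the trisubstituted olefin of the side chain. The closure is run at or below 35 °C in the dark because heat or light could open the 2H-pyran by retro-oxa-6π electrocyclisation and erode the C2 configuration.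

Compound list
1 | (R)-2-methylbutanoic acid | CC[C@@H](C)C(=O)O | starting material
2 | phloroglucinol (benzene-1,3,5-triol) | Oc1cc(O)cc(O)c1 | starting material
3 | (R)-2-methylbutanoyl chloride | CC[C@@H](C)C(=O)Cl | intermediate
4 | (2R)-2-methyl-1-(2,4,6-trihydroxyphenyl)butan-1-one | CC[C@@H](C)C(=O)c1c(O)cc(O)cc1O | intermediate
5 | 3,5-dihydroxy-6,6-dimethyl-2-[(2R)-2-methylbutanoyl]cyclohexa-2,4-dien-1-one (acylfilicinic acid) | CC[C@@H](C)C(=O)C1=C(O)C=C(O)C(C)(C)C1=O | intermediate
6 | 3,5-dihydroxy-4-iodo-6,6-dimethyl-2-[(2R)-2-methylbutanoyl]cyclohexa-2,4-dien-1-one | CC[C@@H](C)C(=O)C1=C(O)C(I)=C(O)C(C)(C)C1=O | intermediate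
7 | 5-chloro-3-hydroxy-4-iodo-6,6-dimethyl-2-[(2R)-2-methylbutanoyl]cyclohexa-2,4-dien-1-one | CC[C@@H](C)C(=O)C1=C(O)C(I)=C(Cl)C(C)(C)C1=O | intermediate
8 | 5-chloro-4-ethenyl-3-hydroxy-6,6-dimethyl-2-[(2R)-2-methylbutanoyl]cyclohexa-2,4-dien-1-one | CC[C@@H](C)C(=O)C1=C(O)C(C=C)=C(Cl)C(C)(C)C1=O | intermediate
9 | (R)-(−)-linalool, (3R)-3,7-dimethylocta-1,6-dien-3-ol | CC(C)=CCC[C@](C)(C=C)O | starting material
10 | 5-{[(3R)-3,7-dimethylocta-1,6-dien-3-yl]oxy}-4-ethenyl-3-hydroxy-6,6-dimethyl-2-[(2R)-2-methylbutanoyl]cyclohexa-2,4-dien-1-one (linalyl enol ether) | CC[C@@H](C)C(=O)C1=C(O)C(C=C)=C(O[C@](C)(CCC=C(C)C)C=C)C(C)(C)C1=O | intermediate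
11 | (2R)-5-hydroxy-2,8,8-trimethyl-6-[(2R)-2-methylbutanoyl]-2-(4-methylpent-3-en-1-yl)-2H-chromen-7(8H)-one | CC[C@@H](C)C(=O)C1=C(O)C2=C(O[C@](C)(CCC=C(C)C)C=C2)C(C)(C)C1=O | target

Total step count: 6. Longest linear sequence: 6 steps (from 1 or 2 to 11).

Steps most likely to fail

Step 6. The addition–elimination may stall, because a tertiary alkoxide must attack a carbon flanked by the gem-dimethyl carbon and the vinyl-bearing carbon of an already deprotonated trione. In the metathesis stage the alkylidene may instead close a cyclopentene onto the trisubstituted olefin of the linalyl chain, and the allyl vinyl ether may undergo a [3,3] shift if warmed. The fallback sets out from 5 and returns at 11. Knoevenagel condensation of 5 with citral (ethylenediammonium diacetate, CH2Cl2, rt) is followed in the same flask by oxa-6π electrocyclisation of the resulting dienone, which should close mainly through the non-chelated oxygen. This builds the pyran from the other side and is not stereocontrolled at C2, so it should give 11 together with the (2S)-configured C2 epimer of the target F1. Because the (R)-acyl centre is fixed, the two are diastereomers and would be separated by preparative HPLC.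

Step 4. Activation may occur at the chelated enol oxygen instead of the free one, and iodine may be lost from the α-iodo dione by halogen exchange with the chloride and HCl that the reagent releases. The fallback sets out from 6 and returns at 10. Sulfonylation of the free enol oxygen (TsCl, Et3N, CH2Cl2, 0 °C) should give the iodo enol tosylate F2 without any acid. Stille vinylation under the conditions of step 5, to which the sulfonate is inert, should give the vinyl enol tosylate F3. F3 then takes the place of 8 in the first stage of step 6, where the alkoxide displaces tosylate at C8a and gives 10.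

Step 5. Oxidative addition at the hindered, tetrasubstituted C–I bond may be slow, which would allow reduction of that bond or insertion into the vinylogous acyl chloride. The fallback sets out from 5 and returns at 8 without palladium or iodine. Three-component condensation of 5 with acetaldehyde and thiophenol (cat. piperidine, CH2Cl2, rt) should give the 1-(phenylsulfanyl)ethyl trione F4. Chlorination as in step 4 should give the chloro sulfide F5, and oxidation with mCPBA (CH2Cl2, −78 °C) the sulfoxide F6. Thermal syn-elimination of F6 (toluene, 90 °C, CaCO3) can only take a hydrogen from the methyl group and should give 8.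

Further compounds
F1 | step 6 | (2S)-5-hydroxy-2,8,8-trimethyl-6-[(2R)-2-methylbutanoyl]-2-(4-methylpent-3-en-1-yl)-2H-chromen-7(8H)-one | CC[C@@H](C)C(=O)C1=C(O)C2=C(O[C@@](C)(CCC=C(C)C)C=C2)C(C)(C)C1=O
F2 | step 4 | 3-hydroxy-2-iodo-6,6-dimethyl-4-[(2R)-2-methylbutanoyl]-5-oxocyclohexa-1,3-dien-1-yl 4-methylbenzenesulfonate | CC[C@@H](C)C(=O)C1=C(O)C(I)=C(OS(=O)(=O)c2ccc(C)cc2)C(C)(C)C1=O
F3 | step 4 | 2-ethenyl-3-hydroxy-6,6-dimethyl-4-[(2R)-2-methylbutanoyl]-5-oxocyclohexa-1,3-dien-1-yl 4-methylbenzenesulfonate | CC[C@@H](C)C(=O)C1=C(O)C(C=C)=C(OS(=O)(=O)c2ccc(C)cc2)C(C)(C)C1=O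
F4 | step 5 | 3,5-dihydroxy-6,6-dimethyl-2-[(2R)-2-methylbutanoyl]-4-[1-(phenylsulfanyl)ethyl]cyclohexa-2,4-dien-1-one (both epimers at the sulfur-bearing carbon) | CC[C@@H](C)C(=O)C1=C(O)C(C(C)Sc2ccccc2)=C(O)C(C)(C)C1=O
F5 | step 5 | 5-chloro-3-hydroxy-6,6-dimethyl-2-[(2R)-2-methylbutanoyl]-4-[1-(phenylsulfanyl)ethyl]cyclohexa-2,4-dien-1-one (both epimers at the sulfur-bearing carbon) | CC[C@@H](C)C(=O)C1=C(O)C(C(C)Sc2ccccc2)=C(Cl)C(C)(C)C1=O
F6 | step 5 | 4-[1-(benzenesulfinyl)ethyl]-5-chloro-3-hydroxy-6,6-dimethyl-2-[(2R)-2-methylbutanoyl]cyclohexa-2,4-dien-1-one (mixture of stereoisomers at carbon and sulfur) | CC[C@@H](C)C(=O)C1=C(O)C(C(C)S(=O)c2ccccc2)=C(Cl)C(C)(C)C1=O
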